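**Retrosynthetic overview**
1. Target 8 ⇐ flavone 6 (sinensetin): the C2 stereocentre is set last by an enantioselective 1,4-reduction of the C2=C3 bond (proposed new step).
2. Flavone 6 ⇐ 2'-hydroxychalcone 4: oxidative 6-endo ring closure forms O1–C2 and the pyranone ring C.
3. Chalcone 4 ⇐ acetophenone 2 + veratraldehyde 3: Claisen–Schmidt condensation forms the C2–C3 bond.
4. Acetophenone 2 ⇐ 3,4,5-trimethoxyphenol 1: Friedel–Crafts acetylation forms the C4–C4a bond.
5. Ring order: rings A and B are bought intact, ring C is closed in step 3, the stereocentre is set in step 4.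

Assumption: the facial sense of the new step 4 cannot be predicted with certainty; the acid enantiomer that gives the 2S ketone is meant, and the first run (chiral HPLC, ECD) shows which one that is.

**Route**

Step 1
Reactants: 1 3,4,5-trimethoxyphenol
Product: 2 1-(6-hydroxy-2,3,4-trimethoxyphenyl)ethan-1-one
Conditions: AcOH, BF3·OEt2 (neat, Lewis acid and medium), 90 °C, 2 h
Reagents that add atoms: acetic acid, CC(=O)O
Why: Friedel–Crafts C-acetylation (Fries-type) of a very electron-rich phenol; the only two free ring positions are equivalent and ortho to OH, so one regioisomer forms, and the deactivated ketone is not acylated again.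

Step 2
Reactants: 2 1-(6-hydroxy-2,3,4-trimethoxyphenyl)ethan-1-one; 3 3,4-dimethoxybenzaldehyde (veratraldehyde)
Product: 4 (E)-3-(3,4-dimethoxyphenyl)-1-(6-hydroxy-2,3,4-trimethoxyphenyl)prop-2-en-1-one
Conditions: KOH (50% aq.), EtOH, rt, 48 h
Reagents that add atoms: none
Why: Claisen–Schmidt (crossed aldol) condensation of the ketone enolate with a non-enolisable aldehyde, followed by E1cB loss of water to the conjugated (E)-enone; in strong base the product rests as its phenolate, which holds back ring closure.

Step 3
Reactants: 4 (E)-3-(3,4-dimethoxyphenyl)-1-(6-hydroxy-2,3,4-trimethoxyphenyl)prop-2-en-1-one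
Product: 6 sinensetin (5,6,7,3',4'-pentamethoxyflavone), via trans-3-iodoflavanone 5 (not isolated)
Conditions: I2 (10 mol%), DMSO, 130 °C, 2 h
Reagents that add atoms: none
Why: Iodine-catalysed oxidative cyclisation: iodine-induced 6-endo attack of the phenol on the enone (anti addition) gives the 3-iodoflavanone, which loses HI to the aromatic 4-pyranone, and DMSO reoxidises HI to I2 as the terminal oxidant.

Step 4
Reactants: 6 sinensetin (5,6,7,3',4'-pentamethoxyflavone)
Product: 8 (2S)-5,6,7,3',4'-pentamethoxyflavanone, via (2S)-flav-3-en-4-ol 7 (not isolated)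
Conditions: TRIP N-triflylphosphoramide (10 mol%, whichever enantiomer leads to the 2S ketone), 2-(2-naphthyl)benzothiazoline (1.5 equiv), toluene, 5 Å MS, 50 °C, 24–48 h
Reagents that add atoms: none
Why: Proposed new method: chiral Brønsted acid-catalysed asymmetric transfer hydrogenation of a flavone C2=C3 bond; the strong acid protonates the 4-carbonyl oxygen (proton shared with 5-OMe) to a 4-hydroxyflavylium ion held in a contact ion pair with the chiral phosphoramidate, whose second basic site binds the N–H of the benzothiazoline, so hydride is passed to one face of C2 (the position where soft nucleophiles add to 4-oxy-benzopyrylium ions, C4 being deactivated by its OH) and the (2S) centre is set irreversibly, after which enol 7 tautomerises to ketone 8 without touching C2; the benzothiazoline does not reduce the neutral flavone, so there is no racemic background, and the weakly basic benzothiazole by-product does not trap the acid; closest known reaction type: chiral phosphoric acid transfer hydrogenation of quinolines and ketimines with Hantzsch esters or benzothiazolines, and chiral-anion-controlled hydride reduction of 1-benzopyrylium ions.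

**Compound list**

1 | 3,4,5-trimethoxyphenol | COc1cc(O)cc(OC)c1OC | starting material
2 | 1-(6-hydroxy-2,3,4-trimethoxyphenyl)ethan-1-one (6'-hydroxy-2',3',4'-trimethoxyacetophenone) | CC(=O)c1c(O)cc(OC)c(OC)c1OC | intermediate
3 | 3,4-dimethoxybenzaldehyde (veratraldehyde) | COc1ccc(C=O)cc1OC | starting material
4 | (E)-3-(3,4-dimethoxyphenyl)-1-(6-hydroxy-2,3,4-trimethoxyphenyl)prop-2-en-1-one (2'-hydroxy-3,4,4',5',6'-pentamethoxychalcone) | COc1ccc(/C=C/C(=O)c2c(O)cc(OC)c(OC)c2OC)cc1OC | intermediate
5 | (±)-trans-(2R*,3R*)-2-(3,4-dimethoxyphenyl)-3-iodo-5,6,7-trimethoxychroman-4-one (racemic, one enantiomer drawn; formed and consumed in step 3) | COc1ccc([C@H]2Oc3cc(OC)c(OC)c(OC)c3C(=O)[C@@H]2I)cc1OC | intermediate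
6 | 2-(3,4-dimethoxyphenyl)-5,6,7-trimethoxy-4H-chromen-4-one (sinensetin) | COc1ccc(-c2cc(=O)c3c(cc(OC)c(OC)c3OC)o2)cc1OC | intermediate
7 | (2S)-2-(3,4-dimethoxyphenyl)-5,6,7-trimethoxy-2H-chromen-4-ol (enol; formed and consumed in step 4) | COc1ccc([C@@H]2C=C(O)c3c(cc(OC)c(OC)c3OC)O2)cc1OC | intermediate
8 | (2S)-2-(3,4-dimethoxyphenyl)-5,6,7-trimethoxychroman-4-one, (2S)-5,6,7,3',4'-pentamethoxyflavanone | COc1ccc([C@@H]2CC(=O)c3c(cc(OC)c(OC)c3OC)O2)cc1OC | target

**Totals**
Total step count: 4
Longest linear sequence: 4 steps (1 → 2 → 4 → 6 → 8)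

**Three steps most likely to fail, with fallbacks**

The most likely to fail is step 4, the proposed new transfer hydrogenation. The flavone may be too weakly basic to be activated, hydride may attack C4 and lead to over-reduced flavenes, or the 5-OMe group may crowd the acid binding site and lower the ee. The fallback uses known chemistry, sets out from chalcone 4 and comes back to the route at target 8. Chalcone 4 is isomerised with NaOAc in refluxing EtOH to (±)-5,6,7,3',4'-pentamethoxyflavanone F1. F1 is then kinetically resolved by asymmetric transfer hydrogenation with a Noyori–Ikariya-type catalyst, Cp*RhCl[(R,R)-TsDPEN] (1 mol%), HCO2H/Et3N (5:2), EtOAc, rt, stopped near 52% conversion. The (2R)-ketone is reduced by hydride delivery anti to the aryl group to the cis alcohol (2R,4R)-2-(3,4-dimethoxyphenyl)-5,6,7-trimethoxychroman-4-ol F2, and the unreacted (2S)-ketone 8 is separated by chromatography (at most 50%).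

Second is step 3. HI at 130 °C could iodinate the activated C8 position or cleave the 5-OMe group. The fallback sets out from acetophenone 2 and comes back at flavone 6 through a Baker–Venkataraman sequence that avoids the chalcone. Acetophenone 2 is O-acylated with 3,4-dimethoxybenzoyl chloride (pyridine, rt) to 2-acetyl-3,4,5-trimethoxyphenyl 3,4-dimethoxybenzoate F3. KOH in pyridine at 50 °C shifts the aroyl group to carbon and gives 1-(3,4-dimethoxyphenyl)-3-(6-hydroxy-2,3,4-trimethoxyphenyl)propane-1,3-dione F4. H2SO4 (cat.) in AcOH at 100 °C cyclodehydrates F4 to 6.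

Third is step 2. The doubly ortho-substituted ketone is hindered, and its phenolate lowers the α-acidity, so condensation with the electron-rich aldehyde can stall. The fallback sets out from 2 and comes back at chalcone 4 with the phenol masked. MOMCl and iPr2NEt in CH2Cl2 give 1-[2,3,4-trimethoxy-6-(methoxymethoxy)phenyl]ethan-1-one F5. Condensation of F5 with 3 (KOH, EtOH, rt) gives (E)-3-(3,4-dimethoxyphenyl)-1-[2,3,4-trimethoxy-6-(methoxymethoxy)phenyl]prop-2-en-1-one F6. HCl (cat.) in MeOH at 40 °C removes the MOM group and gives 4.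

**Further compounds**

F1 | step 4 | (±)-5,6,7,3',4'-pentamethoxyflavanone | COc1ccc(C2CC(=O)c3c(cc(OC)c(OC)c3OC)O2)cc1OC
F2 | step 4 | (2R,4R)-2-(3,4-dimethoxyphenyl)-5,6,7-trimethoxychroman-4-ol (cis) | COc1ccc([C@H]2C[C@@H](O)c3c(cc(OC)c(OC)c3OC)O2)cc1OC
F3 | step 3 | 2-acetyl-3,4,5-trimethoxyphenyl 3,4-dimethoxybenzoate | COc1ccc(C(=O)Oc2cc(OC)c(OC)c(OC)c2C(C)=O)cc1OC
F4 | step 3 | 1-(3,4-dimethoxyphenyl)-3-(6-hydroxy-2,3,4-trimethoxyphenyl)propane-1,3-dione | COc1ccc(C(=O)CC(=O)c2c(O)cc(OC)c(OC)c2OC)cc1OC
F5 | step 2 | 1-[2,3,4-trimethoxy-6-(methoxymethoxy)phenyl]ethan-1-one | CC(=O)c1c(OCOC)cc(OC)c(OC)c1OC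
F6 | step 2 | (E)-3-(3,4-dimethoxyphenyl)-1-[2,3,4-trimethoxy-6-(methoxymethoxy)phenyl]prop-2-en-1-one | COCOc1cc(OC)c(OC)c(OC)c1C(=O)/C=C/c1ccc(OC)c(OC)c1
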